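**Plan**
1. Cut 1: the bond from C1 of the tetralin to the pendant 3,4-dimethoxyphenyl ring, giving (2R,3R)-6,7-dimethoxy-2,3-dimethyltetralin and an arylboronic acid.
2. Enabling feature: without that aryl ring the tetralin has a twofold axis through the midpoints of C2–C3 and C6–C7, so the benzylic CH2 groups C1 and C4 are homotopic and each is para to a methoxy group (C6-OMe for C1, C7-OMe for C4). A direct C–H arylation therefore has no site problem and needs no handle.
3. Cut 2: the two methyl groups go back to ester carbons, and ring B is cut at C1–C2 and C3–C4 into a succinate dianion and 1,2-bis(bromomethyl)-4,5-dimethoxybenzene.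
4. Forward: ring B is closed onto ring A by double alkylation, the esters are taken down to methyl groups, and the pendant aryl ring is attached last.
5. Stereochemistry: C2 and C3 come from the (+)-menthyl ester auxiliaries (trans, R,R); C1 comes from substrate control in the arylation, the aryl entering anti to the C2 methyl.

Key step: step 5

Remark (assumption on the chemistry): the facial sense of the dianion cycloalkylation in step 1 is taken to be that established for dimenthyl succinate with dihalomethanes, where the (−)-menthyl ester leads to the (S,S) ring diester, so the (+)-menthyl ester is used for the (R,R) series; di-(+)-menthyl succinate is treated as a catalogue compound (otherwise one esterification from (+)-menthol and succinyl chloride).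

Step 1
Reactants: 1 di-(+)-menthyl succinate; 2 1,2-bis(bromomethyl)-4,5-dimethoxybenzene
Product: 5 bis[(1S,2R,5S)-menthyl] (2R,3R)-6,7-dimethoxy-1,2,3,4-tetrahydronaphthalene-2,3-dicarboxylate, via dilithium bis-enolate 3 (not isolated), via monoalkylated bromo enolate 4 (not isolated)
Conditions: LiTMP (lithium 2,2,6,6-tetramethylpiperidide, 2.2 equiv), THF, −78 °C; then 2 in THF, −78 °C to −20 °C
Reagents that add atoms: none
Why: The succinate dienolate C-alkylates one benzylic bromide and the remaining ester enolate closes ring B by a 6-exo-tet SN2 reaction (dianion cycloalkylation of dimenthyl succinate with a 1,ω-dihalide), the menthyl groups shielding one face of each enolate carbon so that both new stereocentres should form R with the esters trans.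

Step 2
Reactants: 5 bis[(1S,2R,5S)-menthyl] (2R,3R)-6,7-dimethoxy-1,2,3,4-tetrahydronaphthalene-2,3-dicarboxylate
Product: 6 [(2R,3R)-6,7-dimethoxy-1,2,3,4-tetrahydronaphthalene-2,3-diyl]dimethanol
Conditions: LiAlH4, THF, 0 °C to reflux; then H2O work-up
Reagents that add atoms: none
Why: LiAlH4 ester reduction should take both hindered esters to primary alcohols without touching the stereocentres, and it releases (+)-menthol for recovery.

Step 3
Reactants: 6 [(2R,3R)-6,7-dimethoxy-1,2,3,4-tetrahydronaphthalene-2,3-diyl]dimethanol
Product: 7 [(2R,3R)-6,7-dimethoxy-1,2,3,4-tetrahydronaphthalene-2,3-diyl]bis(methylene) dimethanesulfonate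
Conditions: MsCl (2.5 equiv), Et3N, CH2Cl2, 0 °C
Reagents that add atoms: methanesulfonyl chloride CS(=O)(=O)Cl
Why: Sulfonylation of the two primary alcohols at 0 °C with excess MsCl should give the dimesylate before any cyclisation to the fused tetrahydrofuran can compete.

Step 4
Reactants: 7 [(2R,3R)-6,7-dimethoxy-1,2,3,4-tetrahydronaphthalene-2,3-diyl]bis(methylene) dimethanesulfonate
Product: 8 (2R,3R)-6,7-dimethoxy-2,3-dimethyl-1,2,3,4-tetrahydronaphthalene
Conditions: LiEt3BH (4 equiv), THF, 0 °C to rt
Reagents that add atoms: none
Why: SN2 displacement of the primary mesylates by hydride (LiEt3BH reduction of sulfonates) should turn both CH2OMs groups into methyl groups, and the stereocentres are untouched because they are not the reacting carbons.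

Step 5
Reactants: 8 (2R,3R)-6,7-dimethoxy-2,3-dimethyl-1,2,3,4-tetrahydronaphthalene; 9 (3,4-dimethoxyphenyl)boronic acid
Product: 11 galbulin, via benzylic C1 radical 10 (not isolated)
Conditions: CuOAc (10 mol%), 2,2'-(propane-2,2-diyl)bis(4,4-dimethyl-4,5-dihydrooxazole) (12 mol%), N-fluorobenzenesulfonimide (NFSI, 1.0 equiv), Li2CO3 (1.0 equiv), 8 (2.0 equiv), 9 (1.5 equiv), PhCl, 30 °C
Reagents that add atoms: none
Why: Monovalent copper reduces NFSI to a divalent copper fluoride and the bis(phenylsulfonyl)imidyl radical, which abstracts a hydrogen atom from a benzylic CH2 of 8 to give radical 10; the aryl group of 9 is transmetallated to divalent copper, this aryl–copper species captures 10 to give a trivalent benzyl(aryl)copper, and reductive elimination forms the C1–aryl bond. The closest known reaction type is the copper/NFSI radical-relay arylation of benzylic C–H bonds of alkylarenes with arylboronic acids; no ring is closed. No site selectivity is needed, because the twofold axis of 8 makes C1 and C4 homotopic, and both are activated for hydrogen-atom abstraction by the para methoxy groups at C6 and C7. The new stereocentre C1 is set by substrate control: the planar radical is captured by the bulky ligated aryl–copper on the face anti to the neighbouring C2 methyl, so the aryl ends trans to it and the all-trans (1S,2S,3R) isomer, in which all three substituents can be equatorial, should result. The selectivity that must be secured is mono- over bis-arylation and over attack on the product, which is addressed by using 8 in excess (recovered) and by the steric shielding of the tertiary diaryl C1–H of 11 towards the bulky imidyl radical. Should the electron-rich radical be oxidised to the cation, ipso attack at the boron-bearing carbon of 9, which is para to a methoxy group, leads to the same product.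

**Compound list**
1 | di-(+)-menthyl succinate, bis[(1S,2R,5S)-2-isopropyl-5-methylcyclohexyl] butanedioate | O=C(CCC(=O)O[C@H]1C[C@@H](C)CC[C@@H]1C(C)C)O[C@H]1C[C@@H](C)CC[C@@H]1C(C)C | starting material
2 | 1,2-bis(bromomethyl)-4,5-dimethoxybenzene | COc1cc(CBr)c(CBr)cc1OC | starting material
3 | dilithium bis-enolate of 1 (dilithium 1,4-bis(menthyloxy)buta-1,3-diene-1,4-diolate) | [Li+].[Li+].[O-]C(=CC=C([O-])O[C@H]1C[C@@H](C)CC[C@@H]1C(C)C)O[C@H]1C[C@@H](C)CC[C@@H]1C(C)C | intermediate
4 | lithium ester enolate of di-(+)-menthyl (R)-2-[2-(bromomethyl)-4,5-dimethoxybenzyl]succinate | [Li+].[O-]C(O[C@H]1C[C@@H](C)CC[C@@H]1C(C)C)=C[C@H](C(=O)O[C@H]1C[C@@H](C)CC[C@@H]1C(C)C)Cc1cc(OC)c(OC)cc1CBr | intermediate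
5 | bis[(1S,2R,5S)-menthyl] (2R,3R)-6,7-dimethoxy-1,2,3,4-tetrahydronaphthalene-2,3-dicarboxylate | C1c2cc(OC)c(OC)cc2C[C@@H](C(=O)O[C@H]3C[C@@H](C)CC[C@@H]3C(C)C)[C@@H]1C(=O)O[C@H]1C[C@@H](C)CC[C@@H]1C(C)C | intermediate
6 | [(2R,3R)-6,7-dimethoxy-1,2,3,4-tetrahydronaphthalene-2,3-diyl]dimethanol | C1c2cc(OC)c(OC)cc2C[C@@H](CO)[C@@H]1CO | intermediate
7 | [(2R,3R)-6,7-dimethoxy-1,2,3,4-tetrahydronaphthalene-2,3-diyl]bis(methylene) dimethanesulfonate | C1c2cc(OC)c(OC)cc2C[C@@H](COS(C)(=O)=O)[C@@H]1COS(C)(=O)=O | intermediate
8 | (2R,3R)-6,7-dimethoxy-2,3-dimethyl-1,2,3,4-tetrahydronaphthalene (trans, twofold-symmetric) | C1c2cc(OC)c(OC)cc2C[C@@H](C)[C@@H]1C | intermediate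
9 | (3,4-dimethoxyphenyl)boronic acid | COc1ccc(B(O)O)cc1OC | starting material
10 | (2R,3R)-6,7-dimethoxy-2,3-dimethyl-1,2,3,4-tetrahydronaphthalen-1-yl radical | [CH]1c2cc(OC)c(OC)cc2C[C@@H](C)[C@@H]1C | intermediate
11 | galbulin, (1S,2S,3R)-1-(3,4-dimethoxyphenyl)-6,7-dimethoxy-2,3-dimethyl-1,2,3,4-tetrahydronaphthalene | COc1ccc([C@H]2c3cc(OC)c(OC)cc3C[C@@H](C)[C@@H]2C)cc1OC | target

**Step count**
Total steps: 5. Longest linear sequence: 5 steps.

**Steps most likely to fail**

Step 5 (C–H arylation). Several processes could go wrong:
- poor facial selectivity in the capture of the planar C1 radical, giving the C1/C2 cis isomer;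
- a second arylation at C4;
- oxidation of the electron-rich benzylic radical to the cation, followed by loss of the C2 proton and aromatisation;
- imidation of the dimethoxyarene rings by NFSI.

The fallback sets out from 8 and returns at 11. Benzylic oxidation of 8 with DDQ in aqueous dioxane/AcOH should give the single ketone (2S,3R)-6,7-dimethoxy-2,3-dimethyl-3,4-dihydronaphthalen-1(2H)-one F1, single because C1 and C4 are homotopic. NaBH4 in MeOH then gives (2S,3R)-6,7-dimethoxy-2,3-dimethyl-1,2,3,4-tetrahydronaphthalen-1-ol F2, whose C1 epimers are used together. FeCl3 (10 mol%) in CH2Cl2 with excess 1,2-dimethoxybenzene ionises F2 to the C1 benzylic cation. Friedel–Crafts attack of the arene, para to a methoxy group and anti to the C2 methyl, should give 11; any reversible loss and return of the C2 proton funnels to the all-trans isomer.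

Step 1 (dianion cycloalkylation). Three processes could go wrong:
- electron transfer from the dienolate to the bis-benzylic dibromide, giving 1,4-debromination to an o-quinodimethane and oxidation of the dianion to the fumarate;
- intermolecular double alkylation instead of ring closure;
- weaker facial discrimination with a benzylic electrophile than with a dihalomethane.

The fallback sets out from 2 and returns at 6. Zn dust in dioxane under ultrasound debrominates 2 to 2,3-dimethoxy-5,6-dimethylidenecyclohexa-1,3-diene F3. Dimethyl fumarate traps F3 in situ by Diels–Alder cycloaddition, which should give racemic dimethyl trans-6,7-dimethoxy-1,2,3,4-tetrahydronaphthalene-2,3-dicarboxylate F4. Preparative chromatography on a chiral stationary phase separates the enantiomers to give dimethyl (2R,3R)-6,7-dimethoxy-1,2,3,4-tetrahydronaphthalene-2,3-dicarboxylate F5. LiAlH4 in THF reduces F5 to 6.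

Step 4 (hydride displacement). Hydride may attack at sulfur instead of carbon; the alkoxide so formed would displace the neighbouring mesylate and close a fused tetrahydrofuran.

The fallback sets out from 7 and returns at 8. NaI in refluxing acetone (Finkelstein exchange) should give (2R,3R)-2,3-bis(iodomethyl)-6,7-dimethoxy-1,2,3,4-tetrahydronaphthalene F6. Radical chain reduction with Bu3SnH and AIBN in toluene at 80 °C removes both iodines to give 8.

Further compounds
F1 | step 5 | (2S,3R)-6,7-dimethoxy-2,3-dimethyl-3,4-dihydronaphthalen-1(2H)-one | O=C1c2cc(OC)c(OC)cc2C[C@@H](C)[C@@H]1C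
F2 | step 5 | (2S,3R)-6,7-dimethoxy-2,3-dimethyl-1,2,3,4-tetrahydronaphthalen-1-ol (both C1 epimers) | OC1c2cc(OC)c(OC)cc2C[C@@H](C)[C@@H]1C
F3 | step 1 | 2,3-dimethoxy-5,6-dimethylidenecyclohexa-1,3-diene (o-quinodimethane) | C=C1C=C(OC)C(OC)=CC1=C
F4 | step 1 | racemic dimethyl trans-6,7-dimethoxy-1,2,3,4-tetrahydronaphthalene-2,3-dicarboxylate | C1c2cc(OC)c(OC)cc2C[C@@H](C(=O)OC)[C@@H]1C(=O)OC.C1c2cc(OC)c(OC)cc2C[C@H](C(=O)OC)[C@H]1C(=O)OC
F5 | step 1 | dimethyl (2R,3R)-6,7-dimethoxy-1,2,3,4-tetrahydronaphthalene-2,3-dicarboxylate | C1c2cc(OC)c(OC)cc2C[C@@H](C(=O)OC)[C@@H]1C(=O)OC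
F6 | step 4 | (2R,3R)-2,3-bis(iodomethyl)-6,7-dimethoxy-1,2,3,4-tetrahydronaphthalene | C1c2cc(OC)c(OC)cc2C[C@@H](CI)[C@@H]1CI
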